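Grey, amber and ochre are my earlier flasks: E starts chains, L goes into them as Z, and the charge of X is what differs.

in all of them: L 2.6 M; E 10 mol%

| flask | X | remark | time |
|---|---|---|---|
| grey | 0.60 M | run made earlier |  |
| amber | 0.61 M | run made earlier |  |
| ochre | 0.88 M | run made earlier |  |
| Tuesday's | 0.780 M |  | 2.0 d |
| Sunday's | 0.500 M |  | 2.0 d |

- grey (time / h: Z / %, L / %): 2.00: 9, 89; 6.00: 35, 56; 12.0: 71, 25; 15.0: 77, 13; 25.0: 83, 3
- amber (time / h: Z / %, L / %): 2.00: 7, 89; 6.00: 36, 58; 12.0: 68, 23; 15.0: 75, 14; 25.0: 85, 3
- ochre (time / h: Z / %, L / %): 2.00: 7, 89; 4.00: 19, 74; 6.00: 37, 56; 12.0: 65, 23; 25.0: 79, 3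

(readings scatter by 1.5 percentage points)

- the average divides the monomer in chains by the number of chains begun, living and dead together
- the earlier runs were read with a standard deviation of 1.5 percentage points
- the earlier runs do not show the number of chains; that part of a forecast is a guess

* which of the two ends with the longer chains by the average number of monomer units in a chain (chains begun, living or dead) ("neither" if they lie within 10%) (Tuesday's / Sunday's / neither)
* average number of monomer units in a chain (chains begun, living or dead) at the end, Tuesday's
* average number of monomer units in a chain (chains begun, living or dead) at the end, Sunday's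

1. Z and L do not add up to the charge: at the last reading, 25.0 h, the average of grey and amber misses 13.0% and ochre misses 18.0%, so I read a side reaction, a leak parallel to the chain line, and I assume it spends one X for each L.

2. My first answer divides by the X charged, but that X runs down, so I put the missing L back in and take as average X the charge less half of what the leak spent: 0.436 M for grey and amber, 0.646 M for ochre.

3. The missing share of reacted L over average X reads 0.307 L mol⁻¹ from grey and amber and, separately, 0.287 L mol⁻¹ from ochre; different flasks give these two readings, so I trust their mean, 0.297 L mol⁻¹, the leak ratio: the share of reacted L lost from the chains per unit of average X.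

4. Counting the L as fully reacted by 2.0 d, and solving with X running down, I expect 16.7% lost on Tuesday's and 10.7% on Sunday's.

5. The runs do not show the number of chains, so I commit to a ratio: with equal chains, Tuesday's length is 0.933 of Sunday's, a gap of 6.72%, less than 10%, which means neither.

The forecast says neither, with 8.4 for Tuesday's and 8.9 for Sunday's, and it writes “My guess is that chains begun” equal the E charged.

The flask gives neither, with 15.9 on Tuesday's and 16.4 on Sunday's.

    L + E → J + Z (k = 5.70 × 10⁻⁴ L mol⁻¹ min⁻¹)
    L + J → Z + J, rate k2*[J]*[L] (k = 0.0252 L mol⁻¹ min⁻¹)
    J → D (k = 6.45 × 10⁻⁴ min⁻¹)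
    X + L → Q (k = 4.82 × 10⁻⁴ L mol⁻¹ min⁻¹)

Tuesday's still holds 46.4% of its E at 2.00 d. Against the leak ratio's 16.7%, Tuesday's holds Q 14.3%. The same flask read at 12 h has L 22.4% left, so 77.6% has reacted; the leak ratio then gives 13.8% lost and Z 63.8%, and that flask holds Q 12.2% and Z 65.4%.

Readings and results are simulated for substances that don't exist, and the scatter is random.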